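**Plan**

1. Retrosynthesis: the O-methyl bond and the C5–Br bond of ring A are cut last. Ring A is then cut at C2–C3 and C3–C4, which takes out C3 with its bromine as dibromocarbene and leaves a five-membered ring. The aryl ether bond C1–O goes back to 2-bromophenol and cyclopentenone.
2. Enabling feature (ring A numbered C1 = aryloxy carbon, C2 = methoxy carbon, then C3 to C6): C3 bears bromine and sits next to oxygen-bearing C2, exactly where a dibromocarbene carbon ends up when it is inserted beside a former ketone carbon. The other atoms, C1, C2, C4, C5 and C6, are the five carbons of a 2-aryloxycyclopentenone whose vinyl bromide becomes the C6 bromine.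
3. Forward: ring B is bought. The C1–O bond is made first on cyclopentenone oxide, C6–Br is put on the enone, the ketone is turned into its cross-conjugated silyl dienol ether, and ring A arises by five-to-six ring enlargement.
4. Finish: bromination para to the phenol oxygen gives C5–Br, and O-methylation gives the target.
5. Stereochemistry: the target is achiral; the few stereocenters of intermediates are racemic and are erased in the same step or the next one.

Key step: step 5

Remark: racemic intermediates are written as one enantiomer showing relative configuration, and the ring-A atom numbers given above are used for all intermediates.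

**Route**

Step 1
Reactants: 1 cyclopent-2-en-1-one
Product: 2 6-oxabicyclo[3.1.0]hexan-2-one (2,3-epoxycyclopentanone, racemic)
Conditions: 30% H2O2, NaOH (cat.), MeOH, 0 °C
Reagents that add atoms: hydrogen peroxide, OO
Why: Weitz–Scheffer epoxidation, in which hydroperoxide adds in conjugate fashion to the enone and the enolate closes onto oxygen; the epoxide is necessarily cis-fused and racemic, and both centres are erased in step 2.

Step 2
Reactants: 2 6-oxabicyclo[3.1.0]hexan-2-one; 3 2-bromophenol
Product: 5 2-(2-bromophenoxy)cyclopent-2-en-1-one, via trans-hydroxy ketone 4 (not isolated)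
Conditions: KH (0.1 equiv), THF–DMPU, 65 °C
Reagents that add atoms: none
Why: Epoxide opening followed by E1cB dehydration, in which the phenoxide attacks the carbonyl-activated α-carbon in an SN2 fashion (giving trans 4) and the β-hydroxy ketone loses water under the same basic conditions, a known way from α,β-epoxy ketones and phenols to 2-aryloxy enones; no stereocenter remains.

Step 3
Reactants: 5 2-(2-bromophenoxy)cyclopent-2-en-1-one
Product: 7 3-bromo-2-(2-bromophenoxy)cyclopent-2-en-1-one, via trans-dibromide 6 (not isolated)
Conditions: Br2 (1.0 equiv), CH2Cl2, −20 °C, dark; then Et3N, 0 to 23 °C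
Reagents that add atoms: bromine, BrBr
Why: Bromination–dehydrobromination of an enol ether, in which bromine adds across the aryloxy-substituted double bond, the α-bromo ether carbon ionizes with help from the aryloxy oxygen and Et3N removes the proton from the bromine-bearing carbon, leaving bromine on the β-carbon as in the bromination of cyclopentane-1,2-dione enols; at low temperature the alkene should react ahead of the deactivated ring B.

Step 4
Reactants: 7 3-bromo-2-(2-bromophenoxy)cyclopent-2-en-1-one
Product: 9 {[4-bromo-3-(2-bromophenoxy)cyclopenta-1,3-dien-2-yl]oxy}(tert-butyl)dimethylsilane, via lithium dienolate 8 (not isolated)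
Conditions: LiN(SiMe3)2, THF, −78 °C; then TBSOTf, −78 °C; cold pentane/aq. NaHCO3 work-up, crude product kept below 0 °C and used at once
Reagents that add atoms: tert-butyldimethylsilyl trifluoromethanesulfonate, CC(C)(C)[Si](C)(C)OS(=O)(=O)C(F)(F)F
Why: Kinetic enolization and O-silylation, in which the hindered amide removes a proton from the only α-CH2 (the α' position) at −78 °C to give the cross-conjugated dienolate and the silyl triflate traps it on oxygen; the diene is kept cold because a 1,5-hydrogen shift would move the CH2 group.

Step 5
Reactants: 9 {[4-bromo-3-(2-bromophenoxy)cyclopenta-1,3-dien-2-yl]oxy}(tert-butyl)dimethylsilane; 10 bromoform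
Product: 13 3,6-dibromo-2-(2-bromophenoxy)phenol, via dibromocyclopropane adduct 11 (not isolated), via aryl silyl ether 12 (not isolated)
Conditions: CHBr3 (2 equiv), KOtBu (3 equiv, added in portions), pentane, −40 to 23 °C; then Bu4NF, AcOH, THF, 0 °C
Reagents that add atoms: bromoform (compound 10), BrC(Br)Br
Why: Bromoform and KOtBu give dibromocarbene, which cyclopropanates the silyl enol ether double bond C2=C4 of 9 and so forms C2–C3 and C3–C4; the closest known reaction type is dihalocarbene addition to cyclic silyl enol ethers with ring enlargement to 2-halo enones, including the conversion of 1-indanone silyl enol ethers into 2-halo-1-naphthols. Adduct 11 then opens by disrotatory two-electron electrocyclic cleavage of the ring-fusion bond C2–C4 with loss of the endo bromide, pushed by the siloxy oxygen, so ring A is closed by one-carbon enlargement of the five-membered ring and not by a cyclization. The resulting cation is a cyclohexadienyl cation with its CH2 at C5, that is the para-protonated form of an aryl silyl ether; it should give up that proton to butoxide to furnish 12, which buffered Bu4NF desilylates in the same flask to phenol 13. No stereocenter survives, the two of 11 being destroyed on opening. The carbene must attack the siloxy-substituted trisubstituted alkene and not the tetrasubstituted bromo(aryloxy) alkene, which the higher electron density and lower hindrance of the enol ether should secure. The diene must also stay in its cross-conjugated form, which the low temperature and the portionwise addition of base to bromoform kept in excess while diene remains should secure, since butoxide is then used up in carbene formation before it can deprotonate the ring CH2.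

Step 6
Reactants: 13 3,6-dibromo-2-(2-bromophenoxy)phenol
Product: 14 3,4,6-tribromo-2-(2-bromophenoxy)phenol
Conditions: Br2 (1.0 equiv), CH2Cl2, 0 °C
Reagents that add atoms: bromine, BrBr
Why: Electrophilic aromatic bromination, in which the hydroxyl group is the strongest activator and its only free ortho or para position is the para carbon C5, while C4 is meta to it and ring B is a deactivated bromo diaryl ether ring.

Step 7
Reactants: 14 3,4,6-tribromo-2-(2-bromophenoxy)phenol
Product: 15 1,2,5-tribromo-3-(2-bromophenoxy)-4-methoxybenzene (CNP0117173.0)
Conditions: MeI, K2CO3, acetone, 50 °C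
Reagents that add atoms: iodomethane, CI
Why: Williamson ether synthesis, in which the acidic phenoxide is methylated on oxygen by MeI in an SN2 reaction and nothing else in the molecule is nucleophilic.

**Compound list**

1 | cyclopent-2-en-1-one | O=C1C=CCC1 | starting material
2 | 6-oxabicyclo[3.1.0]hexan-2-one (racemic, cis-fused) | O=C1CC[C@@H]2O[C@H]12 | intermediate
3 | 2-bromophenol | Oc1ccccc1Br | starting material
4 | trans-2-(2-bromophenoxy)-3-hydroxycyclopentan-1-one (racemic) | O=C1CC[C@H](O)[C@H]1Oc1ccccc1Br | intermediate
5 | 2-(2-bromophenoxy)cyclopent-2-en-1-one | O=C1CCC=C1Oc1ccccc1Br | intermediate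
6 | trans-2,3-dibromo-2-(2-bromophenoxy)cyclopentan-1-one (racemic) | O=C1CC[C@H](Br)[C@]1(Br)Oc1ccccc1Br | intermediate
7 | 3-bromo-2-(2-bromophenoxy)cyclopent-2-en-1-one | O=C1CCC(Br)=C1Oc1ccccc1Br | intermediate
8 | lithium 4-bromo-3-(2-bromophenoxy)cyclopenta-1,3-dien-2-olate | [Li+].[O-]C1=CCC(Br)=C1Oc1ccccc1Br | intermediate
9 | {[4-bromo-3-(2-bromophenoxy)cyclopenta-1,3-dien-2-yl]oxy}(tert-butyl)dimethylsilane | CC(C)(C)[Si](C)(C)OC1=CCC(Br)=C1Oc1ccccc1Br | intermediate
10 | bromoform | BrC(Br)Br | starting material
11 | {[3,6,6-tribromo-2-(2-bromophenoxy)bicyclo[3.1.0]hex-2-en-1-yl]oxy}(tert-butyl)dimethylsilane (racemic, cis-fused) | CC(C)(C)[Si](C)(C)O[C@@]12C(Oc3ccccc3Br)=C(Br)C[C@@H]1C2(Br)Br | intermediate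
12 | tert-butyl[3,6-dibromo-2-(2-bromophenoxy)phenoxy]dimethylsilane | CC(C)(C)[Si](C)(C)Oc1c(Br)ccc(Br)c1Oc1ccccc1Br | intermediate
13 | 3,6-dibromo-2-(2-bromophenoxy)phenol | Oc1c(Br)ccc(Br)c1Oc1ccccc1Br | intermediate
14 | 3,4,6-tribromo-2-(2-bromophenoxy)phenol | Oc1c(Br)cc(Br)c(Br)c1Oc1ccccc1Br | intermediate
15 | 1,2,5-tribromo-3-(2-bromophenoxy)-4-methoxybenzene | COc1c(Br)cc(Br)c(Br)c1Oc1ccccc1Br | target

**Step count and risks**

Total step count: 7. Longest linear sequence: 7 steps (1 to 15).

The lability of diene 9 made in step 4 shows up as a failure of step 5 and is counted there.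

Step 5 (key step). What may go wrong: the cross-conjugated diene may isomerize before the carbene reaches it, either by a 1,5-hydrogen shift or by deprotonation of the acidic ring CH2 by butoxide and reprotonation, so that the carbene carbon is inserted into a different ring bond. The carbene may also attack the other double bond, or surplus carbene may attack the phenoxide in a Reimer–Tiemann manner. Fallback: ring A is bought instead of made. Setting out from 2-bromophenol 3, nucleophilic aromatic substitution on 3,6-dibromo-2-fluorobenzaldehyde F1 (purchased; K2CO3, DMF, 90 °C) should give 3,6-dibromo-2-(2-bromophenoxy)benzaldehyde F2. Baeyer–Villiger oxidation (mCPBA, CH2Cl2) should convert it into 3,6-dibromo-2-(2-bromophenoxy)phenyl formate F3, and methanolysis (K2CO3, MeOH) would bring the route back at phenol 13; steps 1 to 5 are bypassed.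

Step 2. What may go wrong: base-induced oligomerization of the epoxy ketone or its rearrangement to the 1,2-dione enol may outrun attack by the hindered, weakly nucleophilic 2-bromophenoxide, or the phenoxide may open the epoxide at the β-carbon. Fallback: the ether bond is made by SN2 displacement on a saturated ketone and the double bond is introduced afterwards. Setting out from 2-bromophenol 3, O-alkylation with 2-chlorocyclopentan-1-one F4 (purchased; K2CO3, acetone, reflux) should give 2-(2-bromophenoxy)cyclopentan-1-one F5. Chlorination at the oxygen-bearing α-carbon (SO2Cl2, CH2Cl2, 0 °C) should give 2-(2-bromophenoxy)-2-chlorocyclopentan-1-one F6, and dehydrochlorination (Li2CO3, LiBr, DMF, 100 °C) would return the route at enone 5.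

Step 3. What may go wrong: bromine may substitute ring B para to the ether oxygen or the α' CH2 through acid-catalysed enolization, or hydrogen bromide may be lost in the wrong direction. Fallback: the C6 bromine is introduced as a vinylogous acid bromide, so no electrophilic bromination is needed. Setting out from 2-bromophenol 3, cyclopentane-1,3-dione F7 (purchased) is first converted by diazo transfer (4-acetamidobenzenesulfonyl azide, Et3N, MeCN) into 2-diazocyclopentane-1,3-dione F8. O–H insertion of its carbenoid into 3, catalysed by Rh2(OAc)4 (CH2Cl2, 40 °C), should give 2-(2-bromophenoxy)-3-hydroxycyclopent-2-en-1-one F9, the enol of the symmetrical 2-aryloxy-1,3-dione. Oxalyl bromide with catalytic DMF (CH2Cl2, 0 °C) would turn it into bromo enone 7; steps 1 to 3 are bypassed.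

Further compounds
F1 | step 5 | 3,6-dibromo-2-fluorobenzaldehyde (purchased) | O=Cc1c(F)c(Br)ccc1Br
F2 | step 5 | 3,6-dibromo-2-(2-bromophenoxy)benzaldehyde | O=Cc1c(Br)ccc(Br)c1Oc1ccccc1Br
F3 | step 5 | 3,6-dibromo-2-(2-bromophenoxy)phenyl formate | O=COc1c(Br)ccc(Br)c1Oc1ccccc1Br
F4 | step 2 | 2-chlorocyclopentan-1-one (purchased, racemic) | O=C1CCCC1Cl
F5 | step 2 | 2-(2-bromophenoxy)cyclopentan-1-one (racemic) | O=C1CCCC1Oc1ccccc1Br
F6 | step 2 | 2-(2-bromophenoxy)-2-chlorocyclopentan-1-one (racemic) | O=C1CCCC1(Cl)Oc1ccccc1Br
F7 | step 3 | cyclopentane-1,3-dione (purchased) | O=C1CCC(=O)C1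
F8 | step 3 | 2-diazocyclopentane-1,3-dione | O=C1CCC(=O)C1=[N+]=[N-]
F9 | step 3 | 2-(2-bromophenoxy)-3-hydroxycyclopent-2-en-1-one | O=C1CCC(O)=C1Oc1ccccc1Br
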